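## Structural features

Compound 26 is a clerodane-type diterpenoid built on a trans-fused octalin: ring A (C10–C1–C2–C3=C4–C5) carries only the trisubstituted alkene with its C4 methyl, whereas ring B (C5–C6–C7–C8–C9–C10) is substituted at every carbon. Six contiguous stereocentres (5R,6R,7S,8R,9R,10S) line ring B; three are quaternary (C5, C8, C9), the C5 and C9 methyls are 1,3-diaxial on the α face and H10 is axial on the β face. C6 and C7 carry trans-diequatorial esters that differ (6α-acetate, 7β-isobutyrate), C8 carries an axial tertiary hydroxyl cis to the equatorial C9 side chain, and that side chain is an (E)-C11=C12 alkene conjugated to a butenolide joined at C13. The fragile groups are the two neighbouring esters (acyl migration, loss of the O6/O7 distinction), the tertiary β-hydroxyl (dehydration, and retro-aldol opening of C8–C9 whenever C11 is a carbonyl group and base is present), the dienyl butenolide (γ-deprotonation, conjugate addition) and the acid-sensitive C3=C4 alkene. The real difficulty is the C8–C9 bond, which joins two quaternary stereocentres next to the quaternary C5 and must be made with the correct relation to the 6,7-dioxygen pattern, together with control of absolute configuration in a molecule without a chiral-pool handle. The key step exploits ring A: the C5–C6 and C10–C9 bonds are trans, C5 is quaternary with a methyl group and C4 carries a methyl, which is the pattern of a [4+2] adduct between an (E)-2-methyl enal (C6, C5, C10, C9, C11) and a 1-methylbutadiene (C1–C4 with the C4 methyl). Because ring A has no other functionality, the only trace the cycloaddition leaves is an alkene one position away from where it is needed.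

## Logic of the disconnections

26 ⇒ 24 + 25. The C12–C13 bond is cut (Heck coupling). The dienyl butenolide is the most base- and nucleophile-sensitive part of 26 and is therefore attached last. The gain is that the heterocycle and the diene disappear from every earlier intermediate. The forward step demands insertion at a vinyl group on the quaternary C9; because C9 has no hydrogen, β-hydride elimination can only give C11=C12.

24 ⇒ 23 ⇒ 22 ⇒ 21 ⇒ 20. The two acyl C–O bonds (O6–acetyl, O7–isobutyryl) are cut one at a time, each after removal of one ether. O6 and O7 are both hindered secondary equatorial hydroxyls and cannot be told apart by reactivity, so they are distinguished by the way they were created (O7 as an acetal ether, O6 as a silyl ether). The gain is that the ester pattern reduces to two orthogonal ethers. The demand is that each deprotection spares the other group, that no acyl group moves to a neighbouring free hydroxyl, and that the tertiary O8 stays free.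

20 ⇒ 19 ⇒ 18 ⇒ 17. The C11=C12 bond is cut (one-carbon olefination) and C11 is taken back to the ester level. The gain is that the side chain shrinks to the carboxyl carbon that the ring closure delivers. The demand is a methylenation without base, because 19 is a β-hydroxy aldehyde that can open ring B by retro-aldol.

17 ⇒ 15. The C8–C9 bond is cut (intramolecular reductive aldol). It is the most congested bond of ring B; making the C9 enolate by hydride conjugate addition forms it under neutral conditions, and the acrylate methylene becomes the C9 methyl. The gain is that ring B opens and two quaternary stereocentres become a ketone and an acrylate. The demand is one face of the ketone and one face of the enolate in a chair that is trans-fused to ring A.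

15 ⇒ 14 ⇒ 11. The C8 ketone is traced to a terminal vinyl group and the C9=CH2 bond is cut (Mannich methylenation). A methyl ketone and an acrylate cannot be made by enolate or organometallic chemistry in each other's presence; a vinyl group is inert to the amide base, and its later oxidation is neutral and leaves the acrylate alone. The gain is that 11 contains a single carbonyl group. The demand is Markovnikov oxidation at an allylic ether and no migration of the acrylate alkene to C9=C10.

11 ⇒ 10 ⇒ 7 + 8. The C6–C7 bond is cut (γ-alkoxyallylboration), then the O6–Si bond. C6 is the formyl carbon of the cycloadduct, and the allyl reagent brings C7, C8, the future C8 methyl and the O7 protecting group in one step. The gain is two stereocentres and three carbons. The demand is reagent control over a neopentyl aldehyde and immediate capping of O6, which could otherwise lactonise onto C11.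

7 ⇒ 6. The alkene is moved back from C3=C4 to C2=C3. The cycloaddition necessarily leaves it at C2=C3; the shift also deletes the temporary C4 stereocentre. The demand is that migration stops at the first trisubstituted position.

6 ⇒ 4 + 5. The C4–C5 and C1–C10 bonds are cut (Diels–Alder). This removes ring A and the C5 and C10 stereocentres in one step and reaches two small achiral components. The demand is enantioface selection on 4; the C6/C9 trans relation follows from the alkene geometry and the regiochemistry from the methyl group of 5.

4 ⇒ 1 + 2 (through 3). The C5=C10 double bond of the enal is cut (Wittig). The gain is two commercial three-carbon pieces. The demand is (E) geometry and handling of the unstable 3 without isolation.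

## Other disconnections considered

Alternative 1: The cut is at the C9–CH3 and C5–CH3 bonds, traced back by 1,2-shifts to the 8β,9β-epoxy-7-ketone A1 of the ent-homodrimane series. In the forward key step a Lewis acid opens the epoxide at C9, the C10 methyl, H5 and the axial C4 methyl migrate in turn, and loss of H3 gives A2.
- In favour: one operation turns a drimane skeleton into the clerodane skeleton and sets C9, C10, C5 and the C3=C4 alkene. The 8β oxygen arrives from the epoxide, and each centre is fixed by an antiperiplanar shift. On the C8/C9 relationship this is better than the chosen plan, whose step 8 must win a facial selection.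
- Against: the ent series is needed, which the usual drimane chiral pool does not supply, so absolute configuration must be bought in an earlier asymmetric step. The cascade can stop part-way by proton loss or divert to hydride shift or ring contraction, and the C7 ketone retards ionisation at C9.
- Also against: A2 still lacks the C6 oxygen (to be introduced at a neopentyl position), needs a 7β-selective reduction and O6/O7 differentiation, and has a saturated C11–C12 chain that must be dehydrogenated.
- Comparison: structurally A2 holds more of the skeleton than 6 (equal or better on carbon count). Mechanistically it relies on substrate stereoelectronics rather than catalyst control. In step count it is judged longer once the route to A1 and the later oxidation-level changes are included.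

Alternative 2: The cut is at C8–C9. In the forward key step copper hydride reduces the acrylate of A3 and the enolate closes ring B onto the C8 ketone to give A4.
- In favour: ring B and both quaternary centres form together under neutral conditions, and both enolate geometries can use the same chair. This is the reaction used as step 8 of the chosen plan, so on this bond the two plans are equal. The PMB ether at O7 of A4 can be removed oxidatively under neutral conditions, which is better than the acetal ether of the chosen plan.
- Against: taken as the central disconnection it leaves open how C5 and C10 of A3 are set in the absolute sense. The PMB-oxy pattern implies an auxiliary-based glycolate aldol, whose acyl group must become a methyl ketone in the presence of the C11 ester and around the methylenation, which costs extra steps and creates an ordering conflict.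
- Comparison: the two are complementary rather than competing. The chosen plan embeds this bond formation and adds a ring-A solution that supplies the absolute configuration; step count is equal for the shared part and shorter in the chosen plan for the C7–C8 unit.

Alternative 3: The cut is at C5–C10 and C8–C9. In the forward key step a chiral Lewis acid joins the silyloxydiene A5 and the dienal A6 to give the ring-B adduct A7.
- In favour: quaternary C9 is set directly with its formyl group, so C11 is already at the right oxidation level (better than the chosen plan). A5 is far more reactive than 5 and its regiochemistry is fixed by the oxygen (better on rate and regiocontrol). A6 has no acidic methylene, unlike 4 (better robustness), and the C6 oxygen is present.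
- Against: ring A remains to be built. The C4–C5 bond must be made at C5, creating that quaternary centre next to C10 on the correct face, and the butenyl end needs functionalisation, a C4 methyl and the C3=C4 alkene. The C7 oxygen and the C8 tertiary hydroxyl (C8 carries hydrogen in A7) need later stereocontrolled oxidation, and A5 must be geometrically pure.
- Comparison: mechanistically the two plans are equal (same class of catalysed cycloaddition). Structurally the alternative fixes C9 early and leaves C5, while the chosen plan fixes C5 early and leaves C9. The ring-A annulation plus C7/C8 oxidation is expected to cost more steps than the alkoxyallylation and reductive aldol of the chosen plan.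

Key step: step 2

Remark on numbering: clerodane numbering is used for all intermediates (ring A: C10, C1–C5; ring B: C5–C10; C11 on C9); α/β refer to the projection in which the C5 methyl is α and H10 is β.
Remark on the structures: mapping 6 onto 26 atom by atom confirms that C5 and C10 of 6 have the geometry of 5R,10S in 26 (the C10 descriptor is R in 6 only because the CIP priorities change); no structure needed correction.
Remark on the precursor: the 4/5 pair is kept as it stands. The methyl ester of 4 is retained deliberately, because a tert-butyl ester would not survive step 3 and the C9 methylene is needed in step 6; the acidity of that methylene is answered by using 4 freshly made, cold and with excess 5.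
Remark on reagent sense: the (R) catalyst in step 2 and the (+)-α-pinene-derived borane in step 4 are the antipodes that the accepted transition-state models assign to the required faces; the mirror-image reagent would be used if the product series proved opposite.
Remark on purchase: 8 and 25 are taken as bought.

## Route

Step 1
Reactants: 1 methyl 3,3-dimethoxypropanoate; 2 2-(triphenylphosphoranylidene)propanal
Product: 4 methyl (E)-4-methyl-5-oxopent-3-enoate, via methyl 3-oxopropanoate 3 (not isolated)
Conditions: CF3CO2H/H2O, CHCl3, 0 °C → rt; organic phase dried; then 2, rt → 45 °C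
Reagents that add atoms: none
Why: Acid hydrolysis unmasks the β-formyl ester 3, which is olefinated at once by the formyl-stabilised ylide (Wittig reaction); a stabilised ylide should give the (E)-enal with CHO trans to CH2CO2Me, and the α-branched enal product is too unreactive to be olefinated a second time.

Step 2
Reactants: 4 methyl (E)-4-methyl-5-oxopent-3-enoate; 5 trans-piperylene
Product: 6 methyl 2-[(1R,5S,6R)-6-formyl-5,6-dimethylcyclohex-3-en-1-yl]acetate
Conditions: (R)-1-(2-methylphenyl)-3,3-diphenyltetrahydro-1H,3H-pyrrolo[1,2-c][1,3,2]oxazaborole·HN(SO2CF3)2 (20 mol %), 5 (5 equiv), CH2Cl2, −78 → −20 °C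
Reagents that add atoms: none
Why: The formyl oxygen of 4 binds to the cationic boron (with the formyl C–H···O contact typical of α-substituted enals), which lowers the LUMO and holds the s-trans enal over one phenyl group so that only the C5-Si/C10-Re face is open; a concerted, asynchronous [4π+2π] cycloaddition with s-cis 5 then forms C1–C10 slightly ahead of C4–C5. The closest known reaction type is the oxazaborolidinium-catalysed enantioselective Diels–Alder reaction of 2-methylacrolein and tiglic aldehyde with 1-substituted butadienes ("ortho" adducts). Ring A is closed by the intermolecular cycloaddition itself, both σ bonds forming suprafacially on diene and dienophile to give a cyclohex-3-ene. C5 (quaternary) is set by the enal face that the catalyst exposes; C10 follows from C5 because addition is suprafacial on the (E)-alkene, which places C6 and C9 trans; C4 follows from the endo preference of the formyl group but is erased in step 3, so an endo/exo mixture is harmless. The step needs regioselectivity, secured by the methyl group of 5 (the unsubstituted terminus has the larger HOMO coefficient and bonds to the β-carbon C10), and enantioface selectivity, secured by the catalyst because the ester carbonyl is a much weaker donor than the aldehyde. The acidic C9 methylene of 4 is the weak point, hence fresh 4, low temperature and excess diene.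

Step 3
Reactants: 6 methyl 2-[(1R,5S,6R)-6-formyl-5,6-dimethylcyclohex-3-en-1-yl]acetate
Product: 7 methyl 2-[(1R,2R)-2-formyl-2,3-dimethylcyclohex-3-en-1-yl]acetate
Conditions: TsOH·H2O (10 mol %), benzene, 70 °C, stopped at full conversion
Reagents that add atoms: none
Why: Acid-catalysed alkene isomerisation: protonation at C2, 1,2-hydride shift from C4 to the tertiary cation and loss of H3 give the trisubstituted C3=C4 alkene and erase the C4 stereocentre; C5 is quaternary and C10 is not next to a carbonyl group, so neither can epimerise.

Step 4
Reactants: 7 methyl 2-[(1R,2R)-2-formyl-2,3-dimethylcyclohex-3-en-1-yl]acetate; 8 3-(methoxymethoxy)prop-1-ene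
Product: 10 methyl 2-[(1R,2R)-2-[(1R,2R)-1-hydroxy-2-(methoxymethoxy)but-3-en-1-yl]-2,3-dimethylcyclohex-3-en-1-yl]acetate, via Z-alkoxyallylborane 9 (not isolated)
Conditions: 8, s-BuLi, THF, −78 °C; (−)-Ipc2BOMe; BF3·OEt2; then 7, −78 °C → rt; pH 7 buffer, 30% H2O2
Reagents that add atoms: none
Why: Asymmetric γ-alkoxyallylboration: the chelated (Z)-allyl anion gives the (Z)-borane 9, whose chair Zimmerman–Traxler transition state puts O6 and O7 syn (the trans-diequatorial pair of ring B), while the isopinocampheyl groups from (+)-α-pinene direct attack to the Si face of the formyl group (6R); the buffered work-up avoids base-induced lactonisation of O6 onto C11.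

Step 5
Reactants: 10 methyl 2-[(1R,2R)-2-[(1R,2R)-1-hydroxy-2-(methoxymethoxy)but-3-en-1-yl]-2,3-dimethylcyclohex-3-en-1-yl]acetate
Product: 11 methyl 2-[(1R,2R)-2-[(1R,2R)-1-(tert-butyldimethylsilyloxy)-2-(methoxymethoxy)but-3-en-1-yl]-2,3-dimethylcyclohex-3-en-1-yl]acetate
Conditions: TBSOTf, 2,6-lutidine, CH2Cl2, −78 → 0 °C
Reagents that add atoms: tert-butyldimethylsilyl trifluoromethanesulfonate, CC(C)(C)[Si](C)(C)OS(=O)(=O)C(F)(F)F
Why: Silylation of the hindered secondary alcohol with the silyl triflate blocks δ-lactonisation onto C11 and makes O6 orthogonal to the acetal ether on O7.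

Step 6
Reactants: 11 methyl 2-[(1R,2R)-2-[(1R,2R)-1-(tert-butyldimethylsilyloxy)-2-(methoxymethoxy)but-3-en-1-yl]-2,3-dimethylcyclohex-3-en-1-yl]acetate
Product: 14 methyl 2-[(1S,2R)-2-[(1R,2R)-1-(tert-butyldimethylsilyloxy)-2-(methoxymethoxy)but-3-en-1-yl]-2,3-dimethylcyclohex-3-en-1-yl]prop-2-enoate, via Mannich base 12 (not isolated), via ammonium iodide 13 (not isolated)
Conditions: LiN(i-Pr)2, THF, −78 °C; CH2=NMe2+ I−, −78 °C → rt; then MeI, MeOH, rt; then NaHCO3 (aq)/CH2Cl2
Reagents that add atoms: N,N-dimethylmethyleneiminium iodide, C=[N+](C)C.[I-]
Why: The C9 methylene is the only C–H acid in 11 (no other carbonyl, the vinyl group is inert), so the ester enolate undergoes a Mannich reaction with the iminium salt; quaternisation and E1cB loss of trimethylamine under bicarbonate give the α-methylene ester without moving the alkene to C9=C10.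

Step 7
Reactants: 14 methyl 2-[(1S,2R)-2-[(1R,2R)-1-(tert-butyldimethylsilyloxy)-2-(methoxymethoxy)but-3-en-1-yl]-2,3-dimethylcyclohex-3-en-1-yl]prop-2-enoate
Product: 15 methyl 2-[(1S,2R)-2-[(1R,2S)-1-(tert-butyldimethylsilyloxy)-2-(methoxymethoxy)-3-oxobutyl]-2,3-dimethylcyclohex-3-en-1-yl]prop-2-enoate
Conditions: PdCl2(Quinox) (5 mol %; Quinox = 2-(4,5-dihydrooxazol-2-yl)quinoline), AgSbF6 (12 mol %), t-BuOOH (aq), CH2Cl2, 0 °C → rt
Reagents that add atoms: tert-butyl hydroperoxide, CC(C)(C)OO
Why: Wacker-type oxidation in its hydroperoxide/Quinox form converts terminal alkenes of protected allylic alcohols into methyl ketones with Markovnikov selectivity; the electron-poor acrylate and the trisubstituted ring alkene do not bind divalent palladium competitively, and the neutral medium leaves C7 (now α to the ketone) unepimerised.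

Step 8
Reactants: 15 methyl 2-[(1S,2R)-2-[(1R,2S)-1-(tert-butyldimethylsilyloxy)-2-(methoxymethoxy)-3-oxobutyl]-2,3-dimethylcyclohex-3-en-1-yl]prop-2-enoate
Product: 17 methyl 6α-(tert-butyldimethylsilyloxy)-8β-hydroxy-7β-(methoxymethoxy)-4,5α,8α,9α-tetramethyl-Δ3-trans-octalin-9β-carboxylate (5R,6R,7S,8R,9R,10S), via copper enolate 16 (not isolated)
Conditions: [(Ph3P)CuH]6 (0.5 equiv), toluene, −40 → 0 °C; NH4Cl (aq)
Reagents that add atoms: none
Why: Conjugate addition of copper hydride to the acrylate gives enolate 16 regiospecifically without exposing the ketone to base, and 16 adds to the C8 ketone through a copper-bridged chair in which ring B is trans-fused, the 6- and 7-oxygens and the C8 methyl are equatorial and the ketone oxygen is axial and syn to the ester, so 8β-OH, 9α-CH3 (the former methylene) and 9β-CO2Me arise together; both enolate geometries can use this chair and the aldolate can equilibrate by retro-aldol, which is why convergence on one isomer is expected (intramolecular reductive aldol).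

Step 9
Reactants: 17 methyl 6α-(tert-butyldimethylsilyloxy)-8β-hydroxy-7β-(methoxymethoxy)-4,5α,8α,9α-tetramethyl-Δ3-trans-octalin-9β-carboxylate
Product: 18 6α-(tert-butyldimethylsilyloxy)-9β-(hydroxymethyl)-7β-(methoxymethoxy)-4,5α,8α,9α-tetramethyl-Δ3-trans-octalin-8β-ol (5R,6R,7S,8R,9S,10S)
Conditions: i-Bu2AlH (4 equiv), CH2Cl2, −78 → 0 °C; KNaC4H4O6 (aq)
Reagents that add atoms: none
Why: Hydride reduction of the hindered methyl ester to the primary alcohol; the aluminium alkoxide of the tertiary hydroxyl is not basic enough for retro-aldol at low temperature, and the silyl and acetal ethers are inert.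

Step 10
Reactants: 18 6α-(tert-butyldimethylsilyloxy)-9β-(hydroxymethyl)-7β-(methoxymethoxy)-4,5α,8α,9α-tetramethyl-Δ3-trans-octalin-8β-ol
Product: 19 6α-(tert-butyldimethylsilyloxy)-8β-hydroxy-7β-(methoxymethoxy)-4,5α,8α,9α-tetramethyl-Δ3-trans-octalin-9β-carbaldehyde (5R,6R,7S,8R,9R,10S)
Conditions: 1,1,1-triacetoxy-1,1-dihydro-1,2-benziodoxol-3(1H)-one (DMP), NaHCO3, CH2Cl2, 0 °C → rt
Reagents that add atoms: none
Why: Hypervalent-iodine oxidation takes the neopentyl primary alcohol to the aldehyde under buffered, non-basic conditions; the tertiary alcohol cannot be oxidised and C9 is quaternary, so nothing can epimerise.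

Step 11
Reactants: 19 6α-(tert-butyldimethylsilyloxy)-8β-hydroxy-7β-(methoxymethoxy)-4,5α,8α,9α-tetramethyl-Δ3-trans-octalin-9β-carbaldehyde
Product: 20 6α-(tert-butyldimethylsilyloxy)-7β-(methoxymethoxy)-4,5α,8α,9α-tetramethyl-9β-vinyl-Δ3-trans-octalin-8β-ol (5R,6R,7S,8R,9R,10S)
Conditions: Zn, CH2Br2, TiCl4, THF (reagent preformed); then 19, CH2Cl2, 0 °C → rt
Reagents that add atoms: dibromomethane, BrCBr
Why: Titanium-mediated methylenation with the zinc gem-dimetallic reagent is non-basic and tolerates free hydroxyl groups, so the β-hydroxy aldehyde is olefinated without the retro-aldol opening of C8–C9 that a phosphorus ylide could trigger.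

Step 12
Reactants: 20 6α-(tert-butyldimethylsilyloxy)-7β-(methoxymethoxy)-4,5α,8α,9α-tetramethyl-9β-vinyl-Δ3-trans-octalin-8β-ol
Product: 21 6α-(tert-butyldimethylsilyloxy)-4,5α,8α,9α-tetramethyl-9β-vinyl-Δ3-trans-octalin-7β,8β-diol
Conditions: ZnBr2, n-PrSH, CH2Cl2, 0 °C
Reagents that add atoms: none
Why: Lewis-acid activation of the acetal ether with a thiol as cation trap removes the methoxymethyl group selectively; the thiol intercepts the oxocarbenium ion before O8 can close a methylene acetal, and the hindered silyl ether survives.

Step 13
Reactants: 21 6α-(tert-butyldimethylsilyloxy)-4,5α,8α,9α-tetramethyl-9β-vinyl-Δ3-trans-octalin-7β,8β-diol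
Product: 22 6α-(tert-butyldimethylsilyloxy)-8β-hydroxy-4,5α,8α,9α-tetramethyl-9β-vinyl-Δ3-trans-octalin-7β-yl 2-methylpropanoate
Conditions: (i-PrCO)2O, DMAP, Et3N, CH2Cl2, rt → 40 °C
Reagents that add atoms: isobutyric anhydride, CC(C)C(=O)OC(=O)C(C)C
Why: Nucleophile-catalysed acylation of the only secondary hydroxyl; the tertiary O8, flanked by two fully substituted carbons, is too hindered to react.

Step 14
Reactants: 22 6α-(tert-butyldimethylsilyloxy)-8β-hydroxy-4,5α,8α,9α-tetramethyl-9β-vinyl-Δ3-trans-octalin-7β-yl 2-methylpropanoate
Product: 23 6α,8β-dihydroxy-4,5α,8α,9α-tetramethyl-9β-vinyl-Δ3-trans-octalin-7β-yl 2-methylpropanoate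
Conditions: HF·pyridine, pyridine/THF, 0 °C → rt
Reagents that add atoms: none
Why: Fluoride desilylation under mildly acidic conditions frees O6 without the alkoxide character that would move the isobutyryl group from O7 to O6.

Step 15
Reactants: 23 6α,8β-dihydroxy-4,5α,8α,9α-tetramethyl-9β-vinyl-Δ3-trans-octalin-7β-yl 2-methylpropanoate
Product: 24 6α-acetoxy-8β-hydroxy-4,5α,8α,9α-tetramethyl-9β-vinyl-Δ3-trans-octalin-7β-yl 2-methylpropanoate
Conditions: Ac2O, DMAP (cat.), pyridine, CH2Cl2, rt
Reagents that add atoms: acetic anhydride, CC(=O)OC(C)=O
Why: Fast catalysed acetylation of the neopentyl secondary hydroxyl outruns acyl migration; the tertiary hydroxyl stays free, and the migration-prone acetate is installed only when no secondary hydroxyl remains.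

Step 16
Reactants: 24 6α-acetoxy-8β-hydroxy-4,5α,8α,9α-tetramethyl-9β-vinyl-Δ3-trans-octalin-7β-yl 2-methylpropanoate; 25 4-bromofuran-2(5H)-one
Product: 26 6α-acetoxy-8β-hydroxy-9β-[(E)-2-(5-oxo-2,5-dihydrofuran-3-yl)ethenyl]-4,5α,8α,9α-tetramethyl-Δ3-trans-octalin-7β-yl 2-methylpropanoate (CNP0207114.1)
Conditions: 25 (1.5 equiv), Pd(OAc)2 (10 mol %), n-Bu4NCl, NaHCO3, DMF, 70 °C
Reagents that add atoms: none
Why: Heck reaction: zerovalent palladium inserts into the activated vinylic C–Br bond of 25, syn carbopalladation places the furanone on the terminal C12, and syn β-hydride elimination can only use H12 because C9 is quaternary, giving the (E)-C11=C12 diene; the mild inorganic base spares the esters and the butenolide.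

## Compound list

1 | methyl 3,3-dimethoxypropanoate | COC(CC(=O)OC)OC | starting material
2 | 2-(triphenylphosphoranylidene)propanal | CC(C=O)=P(c1ccccc1)(c1ccccc1)c1ccccc1 | starting material
3 | methyl 3-oxopropanoate | COC(=O)CC=O | intermediate
4 | methyl (E)-4-methyl-5-oxopent-3-enoate | COC(=O)C/C=C(\C)C=O | intermediate
5 | trans-piperylene, (E)-penta-1,3-diene | C=C/C=C/C | starting material
6 | methyl 2-[(1R,5S,6R)-6-formyl-5,6-dimethylcyclohex-3-en-1-yl]acetate (endo adduct) | O=C[C@@]1(C)[C@@H](C)C=CC[C@@H]1CC(=O)OC | intermediate
7 | methyl 2-[(1R,2R)-2-formyl-2,3-dimethylcyclohex-3-en-1-yl]acetate | O=C[C@@]1(C)C(C)=CCC[C@@H]1CC(=O)OC | intermediate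
8 | 3-(methoxymethoxy)prop-1-ene (allyl methoxymethyl ether) | C=CCOCOC | starting material
9 | [(Z)-3-(methoxymethoxy)allyl]diisopinocampheylborane, isopinocampheyl groups from (+)-α-pinene | COCO/C=C\CB([C@@H]1C[C@@H]2C[C@H]([C@H]1C)C2(C)C)[C@@H]1C[C@@H]2C[C@H]([C@H]1C)C2(C)C | intermediate
10 | methyl 2-[(1R,2R)-2-[(1R,2R)-1-hydroxy-2-(methoxymethoxy)but-3-en-1-yl]-2,3-dimethylcyclohex-3-en-1-yl]acetate | O[C@@H]([C@H](OCOC)C=C)[C@@]1(C)C(C)=CCC[C@@H]1CC(=O)OC | intermediate
11 | O6-tert-butyldimethylsilyl ether of 10 | CC(C)(C)[Si](C)(C)O[C@@H]([C@H](OCOC)C=C)[C@@]1(C)C(C)=CCC[C@@H]1CC(=O)OC | intermediate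
12 | Mannich base: C9-(dimethylaminomethyl) derivative of 11, both C9 epimers | CC(C)(C)[Si](C)(C)O[C@@H]([C@H](OCOC)C=C)[C@@]1(C)C(C)=CCC[C@@H]1C(CN(C)C)C(=O)OC | intermediate
13 | trimethylammonium iodide of 12, both C9 epimers | CC(C)(C)[Si](C)(C)O[C@@H]([C@H](OCOC)C=C)[C@@]1(C)C(C)=CCC[C@@H]1C(C[N+](C)(C)C)C(=O)OC.[I-] | intermediate
14 | methyl 2-[(1S,2R)-2-[(1R,2R)-1-(tert-butyldimethylsilyloxy)-2-(methoxymethoxy)but-3-en-1-yl]-2,3-dimethylcyclohex-3-en-1-yl]prop-2-enoate | CC(C)(C)[Si](C)(C)O[C@@H]([C@H](OCOC)C=C)[C@@]1(C)C(C)=CCC[C@@H]1C(=C)C(=O)OC | intermediate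
15 | methyl 2-[(1S,2R)-2-[(1R,2S)-1-(tert-butyldimethylsilyloxy)-2-(methoxymethoxy)-3-oxobutyl]-2,3-dimethylcyclohex-3-en-1-yl]prop-2-enoate | CC(C)(C)[Si](C)(C)O[C@@H]([C@H](OCOC)C(C)=O)[C@@]1(C)C(C)=CCC[C@@H]1C(=C)C(=O)OC | intermediate
16 | copper enolate of the C9 ester of 15 after hydride addition (phosphine ligands not drawn, enolate geometry open) | CC(C)(C)[Si](C)(C)O[C@@H]([C@H](OCOC)C(C)=O)[C@@]1(C)C(C)=CCC[C@@H]1C(C)=C(OC)O[Cu] | intermediate
17 | methyl 6α-(tert-butyldimethylsilyloxy)-8β-hydroxy-7β-(methoxymethoxy)-4,5α,8α,9α-tetramethyl-Δ3-trans-octalin-9β-carboxylate (5R,6R,7S,8R,9R,10S) | CC(C)(C)[Si](C)(C)O[C@H]1[C@H](OCOC)[C@](C)(O)[C@](C)(C(=O)OC)[C@H]2CCC=C(C)[C@]12C | intermediate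
18 | 9β-hydroxymethyl analogue of 17 (C11 primary alcohol, 8β-OH free) | CC(C)(C)[Si](C)(C)O[C@H]1[C@H](OCOC)[C@](C)(O)[C@](C)(CO)[C@H]2CCC=C(C)[C@]12C | intermediate
19 | 9β-carbaldehyde analogue of 17 (C11 aldehyde) | CC(C)(C)[Si](C)(C)O[C@H]1[C@H](OCOC)[C@](C)(O)[C@](C)(C=O)[C@H]2CCC=C(C)[C@]12C | intermediate
20 | 9β-vinyl compound: 6α-OTBS, 7β-OMOM, 8β-OH | CC(C)(C)[Si](C)(C)O[C@H]1[C@H](OCOC)[C@](C)(O)[C@](C)(C=C)[C@H]2CCC=C(C)[C@]12C | intermediate
21 | 9β-vinyl 7β,8β-diol with 6α-OTBS | CC(C)(C)[Si](C)(C)O[C@H]1[C@H](O)[C@](C)(O)[C@](C)(C=C)[C@H]2CCC=C(C)[C@]12C | intermediate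
22 | 7β-isobutyrate of 21 | CC(C)(C)[Si](C)(C)O[C@H]1[C@H](OC(=O)C(C)C)[C@](C)(O)[C@](C)(C=C)[C@H]2CCC=C(C)[C@]12C | intermediate
23 | 6α,8β-diol 7β-isobutyrate with 9β-vinyl | O[C@H]1[C@H](OC(=O)C(C)C)[C@](C)(O)[C@](C)(C=C)[C@H]2CCC=C(C)[C@]12C | intermediate
24 | 6α-acetate 7β-isobutyrate 8β-ol with 9β-vinyl | CC(=O)O[C@H]1[C@H](OC(=O)C(C)C)[C@](C)(O)[C@](C)(C=C)[C@H]2CCC=C(C)[C@]12C | intermediate
25 | 4-bromofuran-2(5H)-one | O=C1C=C(Br)CO1 | starting material
26 | CNP0207114.1 (5R,6R,7S,8R,9R,10S) | CC(=O)O[C@H]1[C@H](OC(=O)C(C)C)[C@](C)(O)[C@](C)(/C=C/C2=CC(=O)OC2)[C@H]2CCC=C(C)[C@]12C | target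

## Step count and least certain steps

Total step count: 16. Longest linear sequence: 16 steps (1 → 26); 2, 5, 8 and 25 enter as purchased compounds.

Step 2 (key step). The trisubstituted enal may add too slowly, so that acid-induced polymerisation of the diene and dienolisation of 4 at the C9 methylene compete. Enantioface discrimination may be incomplete, or some addition may occur with the reversed ("meta") orientation. Fallback: starting from 4 and 5, an achiral Lewis acid (EtAlCl2, CH2Cl2, −78 °C) gives the racemic adduct, that is 6 together with its enantiomer ent-6 F1. Step 3 then gives 7 with ent-7 F2. The reagent-controlled alkoxyallylboration of step 4 converts 7 into 10 and F2 into the diastereomeric alcohol F3, which should be separable by chromatography. The route is rejoined at 10, at the cost of half the material.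

Step 8. Facial discrimination at the ketone and the enolate may be poor while two quaternary centres form at once, and 1,2-reduction of the α-alkoxy ketone may compete. Fallback: starting from 14, conjugate reduction ([(Ph3P)CuH]6, wet benzene) gives the saturated α-methyl ester F4. Enolisation with LiN(i-Pr)2 and bromination with CBr4 give the tertiary α-bromo ester F5, and the oxidation of step 7 gives the bromo ketone F6. SmI2 in THF at −78 °C then generates a trivalent samarium enolate that closes ring B in a Reformatsky reaction through a tighter, more oxophilic chelate that can also bind O7. The route is rejoined at 17.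

Step 3. The alkene may migrate further (towards C1=C10 or into conjugation with the ester), and the acid may engage the formyl group (Prins-type closure onto C2, or a 1,2-formyl shift through the C4 cation). Fallback: starting from 6, acetalisation (HC(OMe)3, MeOH, cat. TsOH, rt) gives the dimethyl acetal F7. A rhodium hydride isomerisation by addition and β-hydride elimination (RhCl3·3H2O, MeOH, 65 °C) gives the isomerised acetal F8, and hydrolysis (1 M HCl, THF) returns to the route at 7.

Step 16. Insertion at the neopentyl-type vinyl group may be slow, so that base-induced decomposition of 25 and precipitation of palladium take over. Fallback: starting from 24, cross-metathesis with vinylboronic acid pinacol ester using the second-generation Hoveyda–Grubbs catalyst (H2IMes)Cl2Ru=CH(C6H4-2-O-i-Pr) in CH2Cl2 at 40 °C gives the (E)-alkenyl boronate F9. Suzuki coupling of F9 with 25 (Pd(PPh3)4, K3PO4, THF/H2O, 40 °C) reaches 26 directly.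

Step 1. The β-formyl ester 3 may self-condense, or transfer a proton to the weakly basic ylide, before olefination. Fallback: cross-metathesis of purchased methyl but-3-enoate with excess methacrolein, using the same ruthenium catalyst in CH2Cl2 at 40 °C, is expected to give the (E)-enal directly. The route is rejoined at 4 without any unstable aldehyde.

## Further compounds

F1 | step 2 | ent-6, methyl 2-[(1S,5R,6S)-6-formyl-5,6-dimethylcyclohex-3-en-1-yl]acetate | O=C[C@]1(C)[C@H](C)C=CC[C@H]1CC(=O)OC
F2 | step 2 | ent-7, methyl 2-[(1S,2S)-2-formyl-2,3-dimethylcyclohex-3-en-1-yl]acetate | O=C[C@]1(C)C(C)=CCC[C@H]1CC(=O)OC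
F3 | step 2 | diastereomer of 10 from F2 (ring centres inverted, C6 and C7 as in 10) | O[C@@H]([C@H](OCOC)C=C)[C@]1(C)C(C)=CCC[C@H]1CC(=O)OC
F4 | step 8 | saturated α-methyl ester from 14, both C9 epimers | CC(C)(C)[Si](C)(C)O[C@@H]([C@H](OCOC)C=C)[C@@]1(C)C(C)=CCC[C@@H]1C(C)C(=O)OC
F5 | step 8 | α-bromo-α-methyl ester, both C9 epimers | CC(C)(C)[Si](C)(C)O[C@@H]([C@H](OCOC)C=C)[C@@]1(C)C(C)=CCC[C@@H]1C(C)(Br)C(=O)OC
F6 | step 8 | α-bromo-α-methyl ester with C8 methyl ketone, both C9 epimers | CC(C)(C)[Si](C)(C)O[C@@H]([C@H](OCOC)C(C)=O)[C@@]1(C)C(C)=CCC[C@@H]1C(C)(Br)C(=O)OC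
F7 | step 3 | dimethyl acetal of 6 | COC(OC)[C@@]1(C)[C@@H](C)C=CC[C@@H]1CC(=O)OC
F8 | step 3 | dimethyl acetal of 7 | COC(OC)[C@@]1(C)C(C)=CCC[C@@H]1CC(=O)OC
F9 | step 16 | (E)-C12 pinacol boronate of 24 | CC(=O)O[C@H]1[C@H](OC(=O)C(C)C)[C@](C)(O)[C@](C)(/C=C/B3OC(C)(C)C(C)(C)O3)[C@H]2CCC=C(C)[C@]12C
F0 | step 1 | none | none
A1 | alternative 1 | 8β,9β-epoxy-7-oxo-ent-homodrimane 12-O-tert-butyldiphenylsilyl ether | O=C1C[C@@H]2C(C)(C)CCC[C@@]2(C)[C@@]3(CCO[Si](c4ccccc4)(c5ccccc5)C(C)(C)C)O[C@@]13C
A2 | alternative 1 | 8β-hydroxy-7-oxo-clerod-3-ene core with C11–C12 as CH2CH2OTBDPS | C1C(=O)[C@](C)(O)[C@](C)(CCO[Si](c3ccccc3)(c4ccccc4)C(C)(C)C)[C@H]2CCC=C(C)[C@]12C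
A3 | alternative 2 | keto acrylate with 6-OTBS and 7-OPMB (PMB analogue of 15) | CC(C)(C)[Si](C)(C)O[C@@H]([C@H](OCc2ccc(OC)cc2)C(C)=O)[C@@]1(C)C(C)=CCC[C@@H]1C(=C)C(=O)OC
A4 | alternative 2 | decalin with 6α-OTBS, 7β-OPMB, 8β-OH, C9 methyl and methyl ester | CC(C)(C)[Si](C)(C)O[C@H]1[C@H](OCc3ccc(OC)cc3)[C@](C)(O)[C@](C)(C(=O)OC)[C@H]2CCC=C(C)[C@]12C
A5 | alternative 3 | (2Z,4E)-3-(tert-butyldimethylsilyloxy)hexa-2,4-diene | C/C=C(\O[Si](C)(C)C(C)(C)C)/C=C/C
A6 | alternative 3 | (E)-2-methylhepta-2,6-dienal | O=C/C(C)=C/CCC=C
A7 | alternative 3 | ring-B endo cycloadduct with C6 silyl enol ether, C9 methyl and formyl, C10 butenyl | C[C@H]1C=C(O[Si](C)(C)C(C)(C)C)[C@@H](C)[C@H](CCC=C)[C@@]1(C)C=O
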